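The runs are simulated for substances that don't exist, and the scatter is random.

The solid E could not be read in either run, so in my books for the asked flask its entry had to come last, by subtraction. E is the limiting reagent there.

| setting | green | grey | flask |
|---|---|---|---|
| E | 1.3 M | 0.87 M | 1.3 M |
| remark | the very flask that is asked about, followed so far | run made earlier |  |
| time |  |  | 3.0 min |

| run | time / s | D / % | J / % |
|---|---|---|---|
| green | 10.0 | 0 | 0.6 |
| green | 12.0 | 0 | 1.4 |
| green | 20.0 | 0 | 3.9 |
| green | 30.0 | 0 | 7.0 |
| green | 40.0 | 0.2 | 8.1 |
| grey | 10.0 | 0 | 3.6 |
| grey | 15.0 | 0.8 | 5.0 |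
| grey | 30.0 | 1.5 | 9.4 |
| grey | 50.0 | 3.0 | 13.5 |
| grey | 80.0 | 5.8 | 18.7 |
| grey | 120 | 12.1 | 18.9 |

(readings scatter by 1 percentage point)

- the D standing at 3.0 min, as a percentage of the E charged
- concentration of J in solution at 3.0 min, in percent of saturation

- percentages count the E that a species holds: one D counts as two
- solid, in amounts per volume of the solution: E
- the numbers in the tables scatter with a standard deviation of 1 percentage point
- at the start none of E is in solution
- J is what E becomes in solution
- J means what is dissolved; the solid is not counted in it

I took two J to make one D, so the D entry grows with [J] squared. In the grey run the readings of [J] at 80.0 s and 120 s were 18.7 % and 18.9 % of the charge, each with a scatter of 1 percentage point, and I took their mean, 0.164 M, as a working level for that span, while the readings of D went from 5.8 % to 12.1 %. That read 0.0512 M⁻¹ s⁻¹ for a second-order rate constant I call the pairing constant, the molar E passing into D per second divided by [J] squared.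

The green run's [J] at 40.0 s, 0.105 M, lay between the grey run's 0.0818 M at 30.0 s and 0.117 M at 50.0 s, so I let the green flask follow the grey one in molar terms. My books at 3.0 min opened with 0.105 M of E in D at 120 s. Pairing with [J] entered at that working level added 0.0822 M, making 0.187 M, or 14.4 % of the charge. I entered J at 0.164 M, and the solid closed the books at 0.949 M. I put no number on saturation.

The forecast said 17 % D (11 % to 24 %), more than my figure, and 60 % of saturation (45 % to 90 %), on the ground: “So this is a steady state between dissolution and dimerisation, not necessarily saturation.”

The flask gave 16.4 % D and 39.7 % of saturation, below the forecast's range.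

    2 J → D (k = 0.0274 M⁻¹ s⁻¹)
    E ⇌ J, rate k2*(cs2 - [J]) while solid is left; crystals form when [J] > cs2 (solubility = 0.460 M, k = 0.00683 s⁻¹)
    J → L (k = 2.07 × 10⁻⁶ s⁻¹)

In this flask [J] stood at 0.183 M at 3.00 min, above my level. From 1.50 min to 3.00 min, the pairing constant with the mean [J] gives 10 points of D, against 12 points simulated. The same flask read at 8.0 min still had [J] at 14.2 % of the charge, so I carried 0.183 M forward from 3.0 min, which gives 55.9 % D. That neighbouring flask held 59.6 % D.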